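3.07 was the number I started from: with the whole catalyst in maple at 25 °C, that many starting material left for side product at each turn of the catalyst. I called the side constant over the catalysed constant times the catalyst the rival ratio, a selectivity factor. Both steps are first order in starting material, so the ratio stays put while the starting material falls.

the same everywhere: starting material 10 mM; protic impurity 1.00 mM; catalyst 1.0 mM (in portions, 2); time 15 min

| flask | temperature | remark |
|---|---|---|
| maple | 25 °C | the portions of catalyst follow each other after 8.0 s, the first at the start |
| oak | 10 °C | the portions of catalyst follow each other after 8.0 s, the first at the start |
| elm | −5 °C | the portions of catalyst follow each other after 8.0 s, the first at the start |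

    starting material + catalyst → catalyst + target (k1 = 15 M⁻¹ s⁻¹, Ea1 = 53.0 kJ mol⁻¹)
    starting material → side product (k2 = 0.046 s⁻¹, Ea2 = 77.0 kJ mol⁻¹)
    starting material + protic impurity → quenched substrate (k3 = 56 M⁻¹ s⁻¹, Ea3 = 47.0 kJ mol⁻¹)
    2 starting material → self-condensation product (k4 = 4.1 × 10⁻⁴ M⁻¹ s⁻¹, Ea4 = 54.0 kJ mol⁻¹)
    starting material + target ⇌ idle adduct, settled at all times (K5 = 50 M⁻¹, ΔH5 = 3.00 kJ mol⁻¹)
    (constants at 25 °C)

- a species is counted by the starting material in it: one self-condensation product or idle adduct counts as two
- amounts and yields of target count idle adduct too
- two of one species on the left: rate k times its square, two consumed each time
- constants are those at 25 °C; use the activation energies and enthalpies for any other temperature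
- in an amount of target, one idle adduct counts as one target

- the flask that comes out highest in amount of target, in percent of the starting material charged, or "all alike" when all lie within 1.5 percentage points (maple / oak / elm / all alike)
- target at the end, in percent of the starting material charged, maple
- target at the end, in percent of the starting material charged, oak
- target at the end, in percent of the starting material charged, elm

I drew the target curve of maple in fractions of the charge. It began with a slope of 0.450 min⁻¹ on half the catalyst, where the rival ratio stood doubled, so 0.140 of what reacted became target. The protic impurity took 10.0% of the charge early, its pull being faster than the other losses. Self-condensation was far slower than the side step, so I dropped it.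

The knee came with the second portion at 8.0 s. By then 0.652 of the remaining starting material had survived, and target stood at 4.38%. After the knee the share was 0.246 and the half-life 11.4 s, much shorter than the time allowed, so maple's curve ran flat at 18.8%.

Cooling lowered the ratio, since the side step has the higher barrier. In oak the ratio was 1.84 and 0.914 survived to the knee. The half-life after it was 0.843 min, shorter than the time allowed, so oak levelled at 30.7%.

In elm the ratio was 1.04 and 0.983 survived, which gave a level of 43.9%. But the half-life, which I reckoned with the idle adduct left out, was 4.13 min, so my reckoning left 0.0808 of the way to that level unrun at 15 min, and I wrote down 40.4% for elm, the highest of my figures.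

The forecast also put elm highest, with 19% for maple, 30.5% for oak and 39% for elm, on this ground: “Cooling favours the catalysed step over the higher-barrier first-order loss to side product”. Its elm figure stood below mine.

The simulation gave 18.8% for maple, 30.6% for oak and 39.3% for elm, so elm came highest, with 7.92% of starting material and 2.63% of idle adduct still in elm at 15.0 min. The neighbour repeated maple at 50 °C. There the rival ratio rose to 6.49, and 0.0125 of the starting material outlived the first portion, so my level for it was 6.51%. That flask gave 6.53% of target and 83.7% of side product.

All constants stand for no real mixture; the flask was simulated.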